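(Readings and results are simulated with constants of no real substance, noise included.)

Target runs ahead of its isomer at first and behind it later: in the north run 18.2% against 1.1% at 0.250 min, but 34.2% against 45.9% at 3.00 min. So I ask first where that exchange ends.

| flask | substrate | free catalyst | remark | time |
|---|---|---|---|---|
| north-west | 0.061 M | 1.2 mol% | run made earlier |  |
| north | 0.061 M | 4.8 mol% | run made earlier |  |
| flask | 0.061 M | 2.4 mol% |  | 2.5 min |

- north-west (time / min: target / %, isomer of the product / %): 0.250: 5.0, 0.6; 0.833: 13.3, 4.5; 1.33: 16.4, 9.0; 2.00: 18.7, 14.5; 3.00: 20.5, 22.1
- north (time / min: target / %, isomer of the product / %): 0.250: 18.2, 1.1; 0.417: 25.4, 4.7; 0.833: 34.7, 13.3; 1.50: 38.0, 26.3; 3.00: 34.2, 45.9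

(scatter of a reading: 0.3 percentage points)



- how much target the flask holds at 2.5 min, in percent of the substrate charged
- how much isomer of the product the flask holds at 2.5 min, in percent of the substrate charged
- how much substrate the flask holds at 2.5 min, in percent of the substrate charged

1. **The end.** I take target ⇌ isomer of the product as first order both ways. Between 1.50 min and 3.00 min of the north run, both average the same amount, so the isomer's rise gives forward minus back: 0.362 min⁻¹. The window before it then gives the back constant, 0.383 min⁻¹. From these readings I get the end ratio, c(isomer of the product)/c(target) when the exchange balances (the equilibrium constant): 1.95.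

2. **Faster rung.** By the forward step alone, target lasts 1.34 min, shorter than 2.5 min. So I expect target in this flask to come near a quasi-steady state, supply against loss, before the asked time. The north run reads its highest target, 38.0%, at 1.50 min.

3. **Slower rung.** With target flat, isomer climbs towards the ceiling, end ratio times c(target), with a lifetime of 2.61 min, longer than target's. That is about the asked time, so I expect this flask still well below its ceiling.

4. **The forecast.** It gives target 28%, isomer 29.5% and substrate 42.5%. On substrate, which no reading shows, it says: “The apparent constant falls as the runs proceed, so I interpolate”.

5. **The flask.** It gives target 28.7%, isomer 29.7% and substrate 20.8%.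

    substrate + free catalyst → catalyst intermediate A (k = 12.0 M⁻¹ s⁻¹)
    catalyst intermediate A ⇌ catalyst intermediate B (K = 17.0, k = 2.00 s⁻¹)
    catalyst intermediate B ⇌ free catalyst + target (K = 0.0200 M, k = 1.50 s⁻¹)
    2 substrate → self-condensation product (k = 0.0390 M⁻¹ s⁻¹)
    target ⇌ isomer of the product (K = 1.90, k = 0.0130 s⁻¹)

Target and isomer fall inside the forecast's ranges, but substrate stands 22 percentage points lower. Making catalyst intermediate A uses substrate 3.7 times as fast as self-condensation at the start and 8.4 times at the asked time, yet this flask holds 19.6% self-condensation product, each counted as two.

In this flask target is made 1.03 times as fast as it is used up, so I hold it flat: the ceiling is 55.8%, and isomer stands at half of it. Left until 4.0 min, the climb gives 41.1%; the computed neighbour holds 41.0% isomer and 28.3% target.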